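**Retrosynthetic overview**
- Methyl 2-(5-hexadecylfuran-2-yl)acetate is cut inside the side chain between C5' and C6' (counted from the furan). Each of these unactivated CH2 carbons of like polarity is traced back to a carboxylic acid one carbon longer: dodecanoic acid and 6-[5-(2-methoxy-2-oxoethyl)furan-2-yl]hexanoic acid. The two acids are joined as N-hydroxyphthalimide esters by a Ni-electrocatalytic doubly decarboxylative coupling, which expels both activating groups and both extra carbons.
- Enabling feature: the chain is unbranched and heteroatom-free, so C5' and C6' are plain primary radical sites with no stereocentre. Four CH2 groups separate the radical carbon from the furan ring. The furan ring (O1, C2–C5) and the methyl ester are inert to cathodic reduction.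
- The CH2CO2Me arm is placed on the free α-C–H of 6-(furan-2-yl)hexanoic acid by xanthate-based oxidative radical alkylation. The chain CO2H stays free, so the two carboxyl termini are differentiated without protecting groups.
- 6-(Furan-2-yl)hexanoic acid comes from furfural and (4-carboxybutyl)triphenylphosphonium bromide by Wittig olefination and alkene hydrogenation.
- Rings: the furan is bought with furfural and no ring of the target is formed in the route. The phthalimide rings are temporary and leave in the key step.

Key step: step 7

Remark on the chemistry: the target has no stereocentre and no stereogenic double bond. It is achiral, so the given structure is a single species and no enantiocontrol is needed.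

**Step 1**
Reactants: 1 furfural; 2 (4-carboxybutyl)triphenylphosphonium bromide
Product: 4 (Z)-6-(furan-2-yl)hex-5-enoic acid, via potassium ylide carboxylate 3 (not isolated)
Conditions: 2, KOtBu (2.2 equiv), THF, 0 °C; then 1, 0 °C → rt; cold 1 M HCl to pH 4
Reagents that add atoms: potassium tert-butoxide, CC(C)(C)[O-].[K+] (supplies only the K+ of 3; nothing of it remains in 4)
Why: Wittig olefination, in which the non-stabilised ylide 3 (formed with two equivalents of base) adds to the non-enolisable aldehyde 1, and the alkene geometry (mainly Z expected, E equally usable) does not matter because step 2 removes the double bond.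

**Step 2**
Reactants: 4 (Z)-6-(furan-2-yl)hex-5-enoic acid
Product: 5 6-(furan-2-yl)hexanoic acid
Conditions: H2 (1 atm), 5% Pd/C, EtOAc, rt, stopped after uptake of one equivalent of H2
Reagents that add atoms: none
Why: Heterogeneous catalytic hydrogenation, in which the exocyclic disubstituted C=C is reduced on Pd at 1 atm much faster than the aromatic furan, so stopping at one equivalent should leave the ring intact, and no stereocentre arises.

**Step 3**
Reactants: 6 methyl bromoacetate; 7 potassium O-ethyl xanthate
Product: 8 methyl 2-[(ethoxycarbonothioyl)sulfanyl]acetate
Conditions: acetone, 0 °C → rt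
Reagents that add atoms: none
Why: SN2 displacement of the activated primary bromide by the soft sulfur of the xanthate salt.

**Step 4**
Reactants: 5 6-(furan-2-yl)hexanoic acid; 8 methyl 2-[(ethoxycarbonothioyl)sulfanyl]acetate
Product: 9 6-[5-(2-methoxy-2-oxoethyl)furan-2-yl]hexanoic acid
Conditions: 8 (1.5 equiv), dilauroyl peroxide (1.3–1.5 equiv, in portions), degassed ClCH2CH2Cl, reflux
Reagents that add atoms: none
Why: Xanthate-based oxidative radical alkylation of a heteroarene (homolytic aromatic substitution), in which undecyl radicals from the peroxide release the electrophilic •CH2CO2Me radical from 8, this adds to the only free α-carbon of the electron-rich furan, and the peroxide oxidises the oxygen-stabilised allylic radical to a cation that loses H+ and rearomatises while the free CO2H is a spectator.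

**Step 5**
Reactants: 9 6-[5-(2-methoxy-2-oxoethyl)furan-2-yl]hexanoic acid
Product: 10 1,3-dioxoisoindolin-2-yl 6-[5-(2-methoxy-2-oxoethyl)furan-2-yl]hexanoate
Conditions: N-hydroxyphthalimide, DIC, DMAP (cat.), CH2Cl2, rt
Reagents that add atoms: N-hydroxyphthalimide, O=C1c2ccccc2C(=O)N1O
Why: Steglich-type carbodiimide esterification of the only free carboxylic acid gives the redox-active ester under near-neutral conditions that leave the furan and the methyl ester untouched.

**Step 6**
Reactants: 11 dodecanoic acid (lauric acid)
Product: 12 1,3-dioxoisoindolin-2-yl dodecanoate
Conditions: N-hydroxyphthalimide, DIC, DMAP (cat.), CH2Cl2, rt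
Reagents that add atoms: N-hydroxyphthalimide, O=C1c2ccccc2C(=O)N1O
Why: The same Steglich-type carbodiimide esterification, applied to a simple fatty acid.

**Step 7**
Reactants: 10 1,3-dioxoisoindolin-2-yl 6-[5-(2-methoxy-2-oxoethyl)furan-2-yl]hexanoate; 12 1,3-dioxoisoindolin-2-yl dodecanoate
Product: 13 methyl 2-(5-hexadecylfuran-2-yl)acetate
Conditions: 10 (1 equiv), 12 (3 equiv), NiCl2·6H2O (20 mol %), 4,4′,4″-tri-tert-butyl-2,2′:6′,2″-terpyridine (20 mol %), NaI, DMF, undivided cell, (+)Zn | (−)RVC, constant current, ca. 2.5 F per mol of ester, rt, Ar; aq NH4Cl work-up
Reagents that add atoms: none
Why: Cathodically generated low-valent (terpyridine)nickel transfers one electron to each N-acyloxyphthalimide, N–O scission and loss of CO2 release the undecyl radical from 12 and the 5-(furan-2-yl)pentyl radical from 10, and successive capture of both at nickel gives a dialkylnickel(III) species that reductively eliminates the new CH2–CH2 bond. The closest known reaction type is the Ni-electrocatalytic doubly decarboxylative C(sp3)–C(sp3) cross-coupling of two redox-active esters, the reductive counterpart of a mixed Kolbe electrolysis, which is established for pairs of primary alkyl esters. No ring is closed and no stereocentre is created. The step needs cross-coupling over homocoupling, which is secured statistically by the excess of the cheap ester 12, whose homodimer is a hydrocarbon that separates easily from the polar ester 13. It also needs the electron-rich 2,5-dialkylfuran to survive, which the sacrificial zinc anode secures because the anode potential stays far below that at which the ring (O1, C2–C5) is oxidised (the reason a classical anodic Kolbe coupling is not used), while furan and methyl ester are not reduced at the potential that reduces the phthalimide esters. The four CH2 groups between the radical carbon and the ring should make 1,5-hydrogen transfer from the furfurylic CH2 and cyclisation onto the furan slow relative to capture by nickel.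

**Compound list**
1 | furfural (furan-2-carbaldehyde) | O=Cc1ccco1 | starting material
2 | (4-carboxybutyl)triphenylphosphonium bromide | OC(=O)CCCC[P+](c1ccccc1)(c1ccccc1)c1ccccc1.[Br-] | starting material
3 | potassium 5-(triphenyl-λ5-phosphanylidene)pentanoate (ylide carboxylate) | [K+].[O-]C(=O)CCCC=P(c1ccccc1)(c1ccccc1)c1ccccc1 | intermediate
4 | (Z)-6-(furan-2-yl)hex-5-enoic acid (E isomer may accompany it and is used as such) | OC(=O)CCC/C=C\c1ccco1 | intermediate
5 | 6-(furan-2-yl)hexanoic acid | OC(=O)CCCCCc1ccco1 | intermediate
6 | methyl bromoacetate | COC(=O)CBr | starting material
7 | potassium O-ethyl xanthate | CCOC(=S)[S-].[K+] | starting material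
8 | methyl 2-[(ethoxycarbonothioyl)sulfanyl]acetate | CCOC(=S)SCC(=O)OC | intermediate
9 | 6-[5-(2-methoxy-2-oxoethyl)furan-2-yl]hexanoic acid | OC(=O)CCCCCc1ccc(CC(=O)OC)o1 | intermediate
10 | 1,3-dioxoisoindolin-2-yl 6-[5-(2-methoxy-2-oxoethyl)furan-2-yl]hexanoate | O=C(CCCCCc1ccc(CC(=O)OC)o1)ON1C(=O)c2ccccc2C1=O | intermediate
11 | dodecanoic acid (lauric acid) | CCCCCCCCCCCC(=O)O | starting material
12 | 1,3-dioxoisoindolin-2-yl dodecanoate | CCCCCCCCCCCC(=O)ON1C(=O)c2ccccc2C1=O | intermediate
13 | methyl 2-(5-hexadecylfuran-2-yl)acetate | CCCCCCCCCCCCCCCCc1ccc(CC(=O)OC)o1 | target

**Total step count:** 7. **Longest linear sequence:** 5 (steps 1, 2, 4, 5, 7).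

**Steps most likely to fail**

Risk 1, step 7. Three processes may consume 10: homocoupling of the two radicals, hydrodecarboxylation or β-hydride elimination at nickel, and 1,5-hydrogen transfer from the furfurylic position. The fallback sets out from 10 and comes back at 13. It replaces the statistical pairing of two electrophiles by a nucleophile/electrophile pair. 1-Bromoundecane and Mg in THF give undecylmagnesium bromide F1. Treating this with ZnCl2 (0.5 equiv) gives diundecylzinc F2. F2 is then coupled with 10 under NiCl2·glyme and 4,4′-di-tert-butyl-2,2′-bipyridine in THF/DMF at rt. This is a decarboxylative Negishi-type alkyl–alkyl coupling that forms the same CH2–CH2 bond and tolerates the methyl ester.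

Risk 2, step 4. Possible failures are hydrogen abstraction at the furfurylic CH2, addition of undecyl radicals to the ring, and incomplete oxidation of the adduct radical. Separation from the dodecanoic acid formed from the peroxide may also be difficult. Traces of that acid would be harmless, since step 5 turns them into 12. The fallback sets out from 5 and comes back at 9, using polar and cross-coupling chemistry instead of a radical substitution. NBS in DMF at 0 °C in the dark gives 6-(5-bromofuran-2-yl)hexanoic acid F3, which is used at once. Methyl bromoacetate 6 and activated zinc in THF give (2-methoxy-2-oxoethyl)zinc bromide F4. Pd(dba)2/Q-Phos-catalysed coupling of F3 with excess F4 (the first equivalent is consumed by the CO2H) gives 9 after mild acidic work-up. This is a Reformatsky–Negishi α-heteroarylation of an ester.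

Risk 3, step 2. Over-reduction of the furan ring to the tetrahydrofuran, or hydrogenolytic ring opening on palladium, may occur. The fallback sets out from 4 and comes back at 5. It replaces surface catalysis by a metal-free concerted hydrogen transfer that cannot touch an aromatic ring. Diimide F5 is generated in the flask from p-toluenesulfonyl hydrazide and NaOAc in refluxing THF/H2O and reduces only the isolated C=C.

**Further compounds**
F1 | step 7 | undecylmagnesium bromide | CCCCCCCCCCC[Mg]Br
F2 | step 7 | diundecylzinc | CCCCCCCCCCC[Zn]CCCCCCCCCCC
F3 | step 4 | 6-(5-bromofuran-2-yl)hexanoic acid | OC(=O)CCCCCc1ccc(Br)o1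
F4 | step 4 | (2-methoxy-2-oxoethyl)zinc bromide | COC(=O)C[Zn]Br
F5 | step 2 | diimide | N=N
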